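## Retrosynthetic overview
1. Target 10 ⇒ symmetric dimethyl ether 9. The last step is a mono O‑demethylation, and the two OMe groups are equivalent, so there is no regiochemical question.
2. 9 ⇒ carbinol 7. One hydrogenation removes the C=C bond, the O‑benzyl group and the doubly benzylic OH.
3. 7 ⇒ aryllithium from bromostilbene 4 + 4‑(benzyloxy)benzaldehyde 5. The bromine fixes the new Ar–C bond between the two oxygens.
4. 4 ⇒ Wittig reaction of 4‑bromo‑3,5‑dimethoxybenzaldehyde 1 with (2‑hydroxybenzyl)triphenylphosphonium bromide 2, which builds the C2 bridge.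
5. No ring is formed. All three benzene rings are bought, and ring B is attached to ring A first, then ring C.

Assumption: the target has no stereocentre and is achiral, so "single enantiomer" needs no stereocontrol. The alkene geometry of 4 to 7 and the racemic carbinol centre of 7 and 8 are both erased in step 3.

## Route

Step 1
Reactants: 1 4‑bromo‑3,5‑dimethoxybenzaldehyde; 2 (2‑hydroxybenzyl)triphenylphosphonium bromide
Product: 4 2‑[(E)‑2‑(4‑bromo‑3,5‑dimethoxyphenyl)ethenyl]phenol, via potassium 2‑[(triphenyl‑λ5‑phosphanylidene)methyl]phenolate 3 (not isolated)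
Conditions: 2 (1.1 equiv), KOtBu (2.3 equiv), THF, 0 °C, 30 min; then 1, 0 °C → rt; 1 M HCl quench
Reagents that add atoms: none
Why: Wittig olefination, in which two equivalents of base turn 2 into the oxido‑ylide 3, which condenses with the non‑enolisable aldehyde 1 without touching the aryl bromide; E is expected to be major, any Z isomer is carried along, and the ratio does not matter because step 3 saturates the alkene.

Step 2
Reactants: 4 2‑[(E)‑2‑(4‑bromo‑3,5‑dimethoxyphenyl)ethenyl]phenol; 5 4‑(benzyloxy)benzaldehyde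
Product: 7 rac‑2‑[(E)‑2‑(4‑{[4‑(benzyloxy)phenyl](hydroxy)methyl}‑3,5‑dimethoxyphenyl)ethenyl]phenol, via lithium 2‑[(E)‑2‑(4‑lithio‑3,5‑dimethoxyphenyl)ethenyl]phenolate 6 (not isolated)
Conditions: n‑BuLi (2.1 equiv), THF, −78 °C, 30 min; then 5 (1.2 equiv), −78 → 0 °C; sat. aq NH4Cl
Reagents that add atoms: none
Why: Bromine–lithium exchange followed by 1,2‑addition to an aldehyde, in which the first equivalent of n‑BuLi only deprotonates the phenol and the second exchanges the bromide at −78 °C faster than it can add to the stilbene, giving an aryllithium flanked by two OMe groups that adds to 5; the new carbinol centre is formed racemic on purpose because step 3 deletes it.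

Step 3
Reactants: 7 rac‑2‑[(E)‑2‑(4‑{[4‑(benzyloxy)phenyl](hydroxy)methyl}‑3,5‑dimethoxyphenyl)ethenyl]phenol
Product: 9 2‑{2‑[4‑(4‑hydroxybenzyl)‑3,5‑dimethoxyphenyl]ethyl}phenol, via rac‑2‑(2‑{4‑[hydroxy(4‑hydroxyphenyl)methyl]‑3,5‑dimethoxyphenyl}ethyl)phenol 8 (not isolated)
Conditions: H2 (3 bar), 10% Pd/C, EtOH–AcOH 9:1, rt → 40 °C, 16 h
Reagents that add atoms: none
Why: Catalytic hydrogenation and hydrogenolysis, in which Pd/C saturates the stilbene and cleaves the benzyl ether to give 8, whose doubly benzylic C–OH (activated by the p‑OH and the two o‑OMe groups) ionises in AcOH to a p‑quinone methide or benzhydryl cation and is reduced to CH2, removing both the alkene geometry and the racemic centre.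

Step 4
Reactants: 9 2‑{2‑[4‑(4‑hydroxybenzyl)‑3,5‑dimethoxyphenyl]ethyl}phenol
Product: 10 2‑[(4‑hydroxyphenyl)methyl]‑5‑[2‑(2‑hydroxyphenyl)ethyl]‑3‑methoxyphenol (target)
Conditions: NaSEt (5 equiv), DMF, 140 °C, 3 h; then 1 M HCl
Reagents that add atoms: none
Why: SN2 O‑demethylation of an aryl methyl ether by ethanethiolate, where the two OMe groups of 9 are symmetry‑equivalent so either cleavage gives 10, and the phenoxide formed on ring A makes the second aryloxide too poor a leaving group, so the reaction stops at the mono‑ether while the other two phenols ride along as phenoxides.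

## Compound list
1 | 4‑bromo‑3,5‑dimethoxybenzaldehyde | COc1cc(C=O)cc(OC)c1Br | starting material
2 | (2‑hydroxybenzyl)triphenylphosphonium bromide | [Br-].Oc1ccccc1C[P+](c1ccccc1)(c1ccccc1)c1ccccc1 | starting material
3 | potassium 2‑[(triphenyl‑λ5‑phosphanylidene)methyl]phenolate | [K+].[O-]c1ccccc1C=P(c1ccccc1)(c1ccccc1)c1ccccc1 | intermediate
4 | 2‑[(E)‑2‑(4‑bromo‑3,5‑dimethoxyphenyl)ethenyl]phenol (E major, Z carried along) | COc1cc(/C=C/c2ccccc2O)cc(OC)c1Br | intermediate
5 | 4‑(benzyloxy)benzaldehyde | O=Cc1ccc(OCc2ccccc2)cc1 | starting material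
6 | lithium 2‑[(E)‑2‑(4‑lithio‑3,5‑dimethoxyphenyl)ethenyl]phenolate | COc1cc(/C=C/c2ccccc2O[Li])cc(OC)c1[Li] | intermediate
7 | rac‑2‑[(E)‑2‑(4‑{[4‑(benzyloxy)phenyl](hydroxy)methyl}‑3,5‑dimethoxyphenyl)ethenyl]phenol | COc1cc(/C=C/c2ccccc2O)cc(OC)c1C(O)c1ccc(OCc2ccccc2)cc1 | intermediate
8 | rac‑2‑(2‑{4‑[hydroxy(4‑hydroxyphenyl)methyl]‑3,5‑dimethoxyphenyl}ethyl)phenol | COc1cc(CCc2ccccc2O)cc(OC)c1C(O)c1ccc(O)cc1 | intermediate
9 | 2‑{2‑[4‑(4‑hydroxybenzyl)‑3,5‑dimethoxyphenyl]ethyl}phenol | COc1cc(CCc2ccccc2O)cc(OC)c1Cc1ccc(O)cc1 | intermediate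
10 | 2‑[(4‑hydroxyphenyl)methyl]‑5‑[2‑(2‑hydroxyphenyl)ethyl]‑3‑methoxyphenol (achiral) | COc1cc(CCc2ccccc2O)cc(O)c1Cc1ccc(O)cc1 | target

## Step count and risks
Total step count: 4. Longest linear sequence: 4.

**Step 4.** The risk is under‑ or over‑demethylation and a difficult separation of 9, 10 and the bis‑phenol. The fallback desymmetrises ring A at the outset instead of at the end. It sets out from 1 and comes back at 10.
- Compound 1 is mono‑demethylated with a limited amount of BBr3 (CH2Cl2, −78 → 0 °C, recovered 1 recycled) to 4‑bromo‑3‑hydroxy‑5‑methoxybenzaldehyde F3.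
- The phenol is masked with BnBr/K2CO3 in DMF to give 3‑(benzyloxy)‑4‑bromo‑5‑methoxybenzaldehyde F4.
- Wittig reaction with 2 (through 3, as in step 1) gives 2‑[(E)‑2‑(3‑(benzyloxy)‑4‑bromo‑5‑methoxyphenyl)ethenyl]phenol F5.
- n‑BuLi (2.1 equiv, −78 °C) converts it into lithium 2‑[(E)‑2‑(3‑(benzyloxy)‑4‑lithio‑5‑methoxyphenyl)ethenyl]phenolate F6.
- F6 adds to 5 to give rac‑2‑[(E)‑2‑(3‑(benzyloxy)‑4‑{[4‑(benzyloxy)phenyl](hydroxy)methyl}‑5‑methoxyphenyl)ethenyl]phenol F7.
- Hydrogenation under the step 3 conditions passes through rac‑2‑[hydroxy(4‑hydroxyphenyl)methyl]‑5‑[2‑(2‑hydroxyphenyl)ethyl]‑3‑methoxyphenol F8 and delivers 10 directly, with no demethylation needed.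

**Step 2.** The risks are dianion solubility, butyllithium addition to the stilbene and butylation of 6. The fallback replaces the organolithium/aldehyde chemistry with a Pd‑catalysed Negishi sp2–sp3 coupling. It sets out from 4 and comes back at 9.
- Commercial 4‑(benzyloxy)benzyl chloride is inserted with Zn dust/LiCl in THF at 25 °C to give [4‑(benzyloxy)benzyl]zinc chloride F1.
- F1 is added slowly to 4 with Pd(OAc)2/SPhos in THF at 25–50 °C. The free phenol is tolerated because the coupling outruns protonation.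
- This gives 2‑[(E)‑2‑{4‑[4‑(benzyloxy)benzyl]‑3,5‑dimethoxyphenyl}ethenyl]phenol F2.
- Neutral hydrogenation (H2, Pd/C, EtOAc) then gives 9, with no carbinol to remove.

**Step 3.** The risks are incomplete C–O hydrogenolysis and acid‑induced Friedel–Crafts oligomerisation of the quinone methide. The fallback separates the two tasks. It sets out from 7 and comes back at 9.
- Compound 7 is hydrogenated under neutral conditions (H2 1 atm, Pd/C, EtOAc) only as far as 8, which is now isolated.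
- Compound 8 is deoxygenated by ionic hydrogenation (Et3SiH 3 equiv, TFA, CH2Cl2, −20 → 0 °C, dilute). Hydride traps the benzhydryl cation or p‑quinone methide to give 9.

## Further compounds
F1 | step 2 | [4‑(benzyloxy)benzyl]zinc chloride | Cl[Zn]Cc1ccc(OCc2ccccc2)cc1
F2 | step 2 | 2‑[(E)‑2‑{4‑[4‑(benzyloxy)benzyl]‑3,5‑dimethoxyphenyl}ethenyl]phenol | COc1cc(/C=C/c2ccccc2O)cc(OC)c1Cc1ccc(OCc2ccccc2)cc1
F0 | step 3 | none | none
F3 | step 4 | 4‑bromo‑3‑hydroxy‑5‑methoxybenzaldehyde | COc1cc(C=O)cc(O)c1Br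
F4 | step 4 | 3‑(benzyloxy)‑4‑bromo‑5‑methoxybenzaldehyde | COc1cc(C=O)cc(OCc2ccccc2)c1Br
F5 | step 4 | 2‑[(E)‑2‑(3‑(benzyloxy)‑4‑bromo‑5‑methoxyphenyl)ethenyl]phenol | COc1cc(/C=C/c2ccccc2O)cc(OCc2ccccc2)c1Br
F6 | step 4 | lithium 2‑[(E)‑2‑(3‑(benzyloxy)‑4‑lithio‑5‑methoxyphenyl)ethenyl]phenolate | COc1cc(/C=C/c2ccccc2O[Li])cc(OCc2ccccc2)c1[Li]
F7 | step 4 | rac‑2‑[(E)‑2‑(3‑(benzyloxy)‑4‑{[4‑(benzyloxy)phenyl](hydroxy)methyl}‑5‑methoxyphenyl)ethenyl]phenol | COc1cc(/C=C/c2ccccc2O)cc(OCc2ccccc2)c1C(O)c1ccc(OCc2ccccc2)cc1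
F8 | step 4 | rac‑2‑[hydroxy(4‑hydroxyphenyl)methyl]‑5‑[2‑(2‑hydroxyphenyl)ethyl]‑3‑methoxyphenol | COc1cc(CCc2ccccc2O)cc(O)c1C(O)c1ccc(O)cc1
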